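**Strategy.** The plan opens ring C at the aryl–oxygen bond O1–C8a (isoflavan numbering). In ring A, C8a lies meta to both methoxy-bearing carbons C5 and C7, out of reach of electrophilic substitution, so the oxygen is brought in by substitution of a chlorine that 1-chloro-3,5-dimethoxybenzene already carries at that carbon. The key step, a palladium-catalysed intramolecular O-arylation, lets the C2 hydroxyl of an acyclic (R)-2,3-diarylpropan-1-ol displace this chloride and closes the dihydropyran in one operation, with the C3 centre (from an Evans alkylation), the C6 prenyl group and the ring B chromene already in place. The precursor is thus the open-chain chloro alcohol holding every carbon of the target.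

Key step: step 12

Remark: ring A is the benzo ring, ring C the dihydropyran and ring B the chromenyl group on C3; the stereodescriptor of the target corresponds to 3R.

**Step 1**
Reactants: 1 2,4-dihydroxybenzaldehyde
Product: 2 2-hydroxy-4-(methoxymethoxy)benzaldehyde
Conditions: MOMCl (1.1 equiv), K2CO3, acetone, 0 °C → rt
Reagents that add atoms: chloromethyl methyl ether (MOMCl), COCCl
Why: Williamson-type O-alkylation should be selective for the 4-OH because the 2-OH is held in a hydrogen bond to the aldehyde and is far less nucleophilic.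

**Step 2**
Reactants: 2 2-hydroxy-4-(methoxymethoxy)benzaldehyde; 3 3-chloro-3-methylbut-1-yne
Product: 4 4-(methoxymethoxy)-2-[(2-methylbut-3-yn-2-yl)oxy]benzaldehyde
Conditions: DBU, CuCl2 (1 mol%), MeCN, 0 °C → rt
Reagents that add atoms: none
Why: Copper-catalysed propargylic substitution of the tertiary chloride by the remaining phenoxide should give the 1,1-dimethylpropargyl aryl ether, the standard chromene precursor.

**Step 3**
Reactants: 4 4-(methoxymethoxy)-2-[(2-methylbut-3-yn-2-yl)oxy]benzaldehyde
Product: 6 5-(methoxymethoxy)-2,2-dimethyl-2H-chromene-8-carbaldehyde, via allenyl phenol 5 (not isolated)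
Conditions: N,N-diethylaniline, 180 °C
Reagents that add atoms: none
Why: The aromatic propargyl Claisen rearrangement can only reach the ring carbon between the two oxygens (the other ortho carbon bears the formyl group), and the allenyl phenol 5 should close by 1,5-hydrogen shift and oxa-6π electrocyclisation, which places the pyran oxygen ortho to the future C1′.

**Step 4**
Reactants: 6 5-(methoxymethoxy)-2,2-dimethyl-2H-chromene-8-carbaldehyde
Product: 8 [5-(methoxymethoxy)-2,2-dimethyl-2H-chromen-8-yl]acetonitrile, via vinyl formamide 7 (not isolated)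
Conditions: TosMIC, t-BuOK, DME, −40 °C; then MeOH, reflux
Reagents that add atoms: 4-toluenesulfonylmethyl isocyanide (TosMIC), [C-]#[N+]CS(=O)(=O)c1ccc(C)cc1
Why: Van Leusen reductive cyanation: the TosMIC anion adds to the aldehyde, the oxazoline opens to formamide 7, and methanolysis with loss of sulfinate and methyl formate should give the one-carbon-homologated nitrile without touching the chromene or the MOM ether.

**Step 5**
Reactants: 8 [5-(methoxymethoxy)-2,2-dimethyl-2H-chromen-8-yl]acetonitrile
Product: 9 [5-(methoxymethoxy)-2,2-dimethyl-2H-chromen-8-yl]acetic acid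
Conditions: KOH, EtOH/H2O, 85 °C; then 1 M HCl, 0 °C, to pH 3
Reagents that add atoms: water, O; potassium hydroxide, [K+].[OH-]
Why: Alkaline nitrile hydrolysis is compatible with the base-stable MOM ether and chromene, and the cold, brief acidification should spare the acetal.

**Step 6**
Reactants: 9 [5-(methoxymethoxy)-2,2-dimethyl-2H-chromen-8-yl]acetic acid; 10 (4R)-4-benzyl-1,3-oxazolidin-2-one
Product: 12 (4R)-4-benzyl-3-{[5-(methoxymethoxy)-2,2-dimethyl-2H-chromen-8-yl]acetyl}-1,3-oxazolidin-2-one, via mixed pivalic anhydride 11 (not isolated)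
Conditions: PivCl, Et3N, THF, −20 °C; then 10, LiCl, −20 °C → rt
Reagents that add atoms: none
Why: N-Acylation of the oxazolidinone through the mixed anhydride 11 should occur at the less hindered arylacetyl carbonyl.

**Step 7**
Reactants: 13 1-chloro-3,5-dimethoxybenzene; 14 1-bromo-3-methylbut-2-ene (prenyl bromide)
Product: 16 5-chloro-1,3-dimethoxy-2-(3-methylbut-2-en-1-yl)benzene, via aryllithium 15 (not isolated)
Conditions: n-BuLi, THF, 0 °C; then CuI (5 mol%), 14, −78 °C → rt
Reagents that add atoms: none
Why: Directed ortho-metalation under coordination control: n-BuLi is held by both methoxy groups and should remove the hydrogen between them (methoxy outranks chlorine as a directing group for n-BuLi), and aryllithium 15 is alkylated at the primary carbon of prenyl bromide.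

**Step 8**
Reactants: 16 5-chloro-1,3-dimethoxy-2-(3-methylbut-2-en-1-yl)benzene
Product: 19 [6-chloro-2,4-dimethoxy-3-(3-methylbut-2-en-1-yl)phenyl]methanol, via aryllithium 17 (not isolated), via aldehyde 18 (not isolated)
Conditions: s-BuLi, TMEDA, THF, −78 °C; DMF, −78 → 0 °C; then MeOH, NaBH4, 0 °C
Reagents that add atoms: N,N-dimethylformamide (DMF), CN(C)C=O
Why: The two remaining ring hydrogens of 16 are equivalent and each is flanked by chlorine and methoxy, so ortho-lithiation at −78 °C (below the temperature of LiCl loss), formylation with DMF and borohydride reduction in the same flask should give the benzylic alcohol with no regiochemical question.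

**Step 9**
Reactants: 19 [6-chloro-2,4-dimethoxy-3-(3-methylbut-2-en-1-yl)phenyl]methanol
Product: 20 2-(bromomethyl)-1-chloro-3,5-dimethoxy-4-(3-methylbut-2-en-1-yl)benzene
Conditions: CBr4, PPh3, CH2Cl2, 0 °C
Reagents that add atoms: carbon tetrabromide, BrC(Br)(Br)Br
Why: The Appel reaction converts the electron-rich benzylic alcohol into the bromide under neutral conditions that should leave the prenyl double bond alone.

**Step 10**
Reactants: 12 (4R)-4-benzyl-3-{[5-(methoxymethoxy)-2,2-dimethyl-2H-chromen-8-yl]acetyl}-1,3-oxazolidin-2-one; 20 2-(bromomethyl)-1-chloro-3,5-dimethoxy-4-(3-methylbut-2-en-1-yl)benzene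
Product: 22 (4R)-4-benzyl-3-{(2R)-3-[6-chloro-2,4-dimethoxy-3-(3-methylbut-2-en-1-yl)phenyl]-2-[5-(methoxymethoxy)-2,2-dimethyl-2H-chromen-8-yl]propanoyl}-1,3-oxazolidin-2-one, via sodium enolate 21 (not isolated)
Conditions: NaHMDS, THF, −78 °C; then 20, −78 → −30 °C
Reagents that add atoms: none
Why: Evans asymmetric alkylation: the chelated sodium (Z)-enolate 21 should be attacked by the benzylic bromide on the face opposite the benzyl group of the (R)-auxiliary, which sets the new centre (the future C3) as R.

**Step 11**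
Reactants: 22 the alkylated imide
Product: 23 (2R)-3-[6-chloro-2,4-dimethoxy-3-(3-methylbut-2-en-1-yl)phenyl]-2-[5-(methoxymethoxy)-2,2-dimethyl-2H-chromen-8-yl]propan-1-ol
Conditions: LiBH4, H2O (1 equiv), Et2O, 0 °C
Reagents that add atoms: none
Why: Reductive cleavage of the imide with LiBH4 should give the primary alcohol without epimerising the α-aryl centre and leave the aryl chloride, both alkenes and the MOM ether untouched.

**Step 12**
Reactants: 23 the (2R)-chloro alcohol
Product: 24 (3R)-5,7-dimethoxy-3-[5-(methoxymethoxy)-2,2-dimethyl-2H-chromen-8-yl]-6-(3-methylbut-2-en-1-yl)-3,4-dihydro-2H-chromene (O-MOM Kanzonol I)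
Conditions: [Pd(allyl)Cl]2 (2.5 mol%), RockPhos (6 mol%), Cs2CO3, toluene, 90 °C
Reagents that add atoms: none
Why: Buchwald–Hartwig-type C–O coupling run intramolecularly: zerovalent palladium, formed in situ and held by the bulky biaryl phosphine, inserts into the C8a–Cl bond, the caesium alkoxide of the C2 hydroxyl replaces chloride on divalent palladium to give a seven-membered oxapalladacycle, and C–O reductive elimination forms O1–C8a. The closest known reaction type is the palladium-catalysed cyclisation of 3-(2-halophenyl)propan-1-ols to chromans with dialkylbiaryl phosphines and carbonate base. Ring C closes as a six-membered ring in a 6-exo sense at the aromatic carbon; no new stereocentre is formed, and C3, which carries no acidic hydrogen under Cs2CO3 and takes no part in any bond made or broken, should keep its R configuration. The selectivity needed is reductive elimination over β-hydride elimination of the primary alkoxide (which would give the aldehyde and the dechlorinated arene); the very bulky, electron-rich ligand and the chelate that holds oxygen and C8a cis on palladium should secure it. Chemoselectivity rests on 23 holding a single carbon–halogen bond, while the prenyl and chromene double bonds cannot reach the arylpalladium centre in a Heck sense and the MOM ether is inert to carbonate.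

**Step 13**
Reactants: 24 O-MOM Kanzonol I
Product: 25 Kanzonol I, (3R)-8-[5,7-dimethoxy-6-(3-methylbut-2-en-1-yl)-3,4-dihydro-2H-chromen-3-yl]-2,2-dimethyl-2H-chromen-5-ol
Conditions: p-TsOH·H2O (0.2 equiv), MeOH, 40 °C
Reagents that add atoms: none
Why: Acid-catalysed transacetalisation to methanol should remove the phenolic MOM group under conditions mild enough for the chromene and for the prenyl group, which is flanked by two methoxy groups and cannot cyclise.

**Compound list**
1 | 2,4-dihydroxybenzaldehyde | O=Cc1ccc(O)cc1O | starting material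
2 | 2-hydroxy-4-(methoxymethoxy)benzaldehyde | COCOc1ccc(C=O)c(O)c1 | intermediate
3 | 3-chloro-3-methylbut-1-yne | C#CC(C)(C)Cl | starting material
4 | 4-(methoxymethoxy)-2-[(2-methylbut-3-yn-2-yl)oxy]benzaldehyde | COCOc1ccc(C=O)c(OC(C)(C)C#C)c1 | intermediate
5 | 2-hydroxy-4-(methoxymethoxy)-3-(3-methylbuta-1,2-dien-1-yl)benzaldehyde | COCOc1ccc(C=O)c(O)c1C=C=C(C)C | intermediate (not isolated)
6 | 5-(methoxymethoxy)-2,2-dimethyl-2H-chromene-8-carbaldehyde | COCOc1ccc(C=O)c2OC(C)(C)C=Cc12 | intermediate
7 | N-{2-[5-(methoxymethoxy)-2,2-dimethyl-2H-chromen-8-yl]-1-(4-methylbenzenesulfonyl)ethenyl}formamide (mixture of alkene isomers) | O=CNC(=Cc1ccc(OCOC)c2C=CC(C)(C)Oc12)S(=O)(=O)c1ccc(C)cc1 | intermediate (not isolated)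
8 | [5-(methoxymethoxy)-2,2-dimethyl-2H-chromen-8-yl]acetonitrile | N#CCc1ccc(OCOC)c2C=CC(C)(C)Oc12 | intermediate
9 | [5-(methoxymethoxy)-2,2-dimethyl-2H-chromen-8-yl]acetic acid | OC(=O)Cc1ccc(OCOC)c2C=CC(C)(C)Oc12 | intermediate
10 | (4R)-4-benzyl-1,3-oxazolidin-2-one | O=C1N[C@H](Cc2ccccc2)CO1 | starting material
11 | [5-(methoxymethoxy)-2,2-dimethyl-2H-chromen-8-yl]acetic pivalic anhydride | CC(C)(C)C(=O)OC(=O)Cc1ccc(OCOC)c2C=CC(C)(C)Oc12 | intermediate (not isolated)
12 | (4R)-4-benzyl-3-{[5-(methoxymethoxy)-2,2-dimethyl-2H-chromen-8-yl]acetyl}-1,3-oxazolidin-2-one | O=C1OC[C@@H](Cc2ccccc2)N1C(=O)Cc1ccc(OCOC)c2C=CC(C)(C)Oc12 | intermediate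
13 | 1-chloro-3,5-dimethoxybenzene | COc1cc(Cl)cc(OC)c1 | starting material
14 | 1-bromo-3-methylbut-2-ene | CC(C)=CCBr | starting material
15 | (4-chloro-2,6-dimethoxyphenyl)lithium | [Li]c1c(OC)cc(Cl)cc1OC | intermediate (not isolated)
16 | 5-chloro-1,3-dimethoxy-2-(3-methylbut-2-en-1-yl)benzene | COc1cc(Cl)cc(OC)c1CC=C(C)C | intermediate
17 | [6-chloro-2,4-dimethoxy-3-(3-methylbut-2-en-1-yl)phenyl]lithium | [Li]c1c(Cl)cc(OC)c(CC=C(C)C)c1OC | intermediate (not isolated)
18 | 6-chloro-2,4-dimethoxy-3-(3-methylbut-2-en-1-yl)benzaldehyde | O=Cc1c(Cl)cc(OC)c(CC=C(C)C)c1OC | intermediate (not isolated)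
19 | [6-chloro-2,4-dimethoxy-3-(3-methylbut-2-en-1-yl)phenyl]methanol | OCc1c(Cl)cc(OC)c(CC=C(C)C)c1OC | intermediate
20 | 2-(bromomethyl)-1-chloro-3,5-dimethoxy-4-(3-methylbut-2-en-1-yl)benzene | BrCc1c(Cl)cc(OC)c(CC=C(C)C)c1OC | intermediate
21 | sodium (Z)-enolate of 12 | [Na+].[O-]/C(=C\c1ccc(OCOC)c2C=CC(C)(C)Oc12)N1[C@H](Cc2ccccc2)COC1=O | intermediate (not isolated)
22 | (4R)-4-benzyl-3-{(2R)-3-[6-chloro-2,4-dimethoxy-3-(3-methylbut-2-en-1-yl)phenyl]-2-[5-(methoxymethoxy)-2,2-dimethyl-2H-chromen-8-yl]propanoyl}-1,3-oxazolidin-2-one | O=C1OC[C@@H](Cc2ccccc2)N1C(=O)[C@H](Cc1c(Cl)cc(OC)c(CC=C(C)C)c1OC)c1ccc(OCOC)c2C=CC(C)(C)Oc12 | intermediate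
23 | (2R)-3-[6-chloro-2,4-dimethoxy-3-(3-methylbut-2-en-1-yl)phenyl]-2-[5-(methoxymethoxy)-2,2-dimethyl-2H-chromen-8-yl]propan-1-ol | OC[C@H](Cc1c(Cl)cc(OC)c(CC=C(C)C)c1OC)c1ccc(OCOC)c2C=CC(C)(C)Oc12 | intermediate
24 | (3R)-5,7-dimethoxy-3-[5-(methoxymethoxy)-2,2-dimethyl-2H-chromen-8-yl]-6-(3-methylbut-2-en-1-yl)-3,4-dihydro-2H-chromene | COc1cc2c(c(OC)c1CC=C(C)C)C[C@H](c1ccc(OCOC)c3c1OC(C)(C)C=C3)CO2 | intermediate
25 | Kanzonol I | COc1cc2c(c(OC)c1CC=C(C)C)C[C@H](c1ccc(O)c3c1OC(C)(C)C=C3)CO2 | target

**Step count.** 13 steps in total. The longest linear sequence is 10 steps (steps 1–6 and 10–13, from 2,4-dihydroxybenzaldehyde); the ring A branch (steps 7–9) joins at step 10.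

**Steps most likely to fail**

Step 10. The hindered, ionisation-prone benzylic bromide may react too slowly with the stabilised arylacetyl enolate, which would then fragment to the aryl ketene on warming, giving low conversion and eroded diastereoselectivity. Fallback: the auxiliary is given up in favour of a racemic route with resolution. Nitrile 8 is deprotonated with LDA (THF, −78 °C) to the far more nucleophilic lithiated nitrile F1 and alkylated with 20 to give the racemic nitrile F2. DIBAL-H (toluene, −78 °C) and aqueous work-up should give the racemic aldehyde F3, NaBH4 (MeOH, 0 °C) the racemic alcohol F4, and preparative chiral SFC would separate 23 from its (S)-enantiomer F5. The fallback sets out from 8 and 20 and comes back at 23.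

Step 12. β-Hydride elimination from the palladium alkoxide (oxidation of the alcohol with loss of chlorine from the arene) or sluggish oxidative addition into the electron-rich, ortho-substituted aryl chloride may outrun ring closure. Fallback: a transition-metal-free elimination–addition that forms the same O1–C8a bond. Treatment of 23 with LiTMP (3 equiv, THF, −78 → 0 °C) should form the alkoxide, remove the C8 hydrogen between chlorine and methoxy and expel LiCl to give the aryne alkoxide F6. The tethered alkoxide adds at C8a, the aryne carbon remote from the C7 methoxy group and the only one the tether can reach, and the C8 aryllithium F7 is protonated on work-up. The fallback sets out from 23 and comes back at 24.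

Step 7. Competing lithiation next to chlorine, followed by loss of LiCl through an aryne, would give regioisomers and oligomers. Fallback: the prenyl position is fixed first and chlorine is brought in by sterically controlled C–H borylation. The new starting material 1,3-dimethoxybenzene F8 is lithiated between its methoxy groups (n-BuLi, THF, 0 °C) to 2,6-dimethoxyphenyllithium F9 and prenylated with 14 to 1,3-dimethoxy-2-prenylbenzene F10. [Ir(cod)OMe]2, 4,4′-di-tert-butyl-2,2′-bipyridine and B2pin2 should borylate the only unhindered C–H, para to the prenyl group, to give the aryl boronate F11, and CuCl2 (MeOH/H2O, 80 °C) should convert C–B into C–Cl. The fallback sets out from 14 and F8 and comes back at 16.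

**Further compounds**
F1 | step 10 | lithiated [5-(methoxymethoxy)-2,2-dimethyl-2H-chromen-8-yl]acetonitrile | [Li]C(C#N)c1ccc(OCOC)c2C=CC(C)(C)Oc12
F2 | step 10 | racemic 3-[6-chloro-2,4-dimethoxy-3-(3-methylbut-2-en-1-yl)phenyl]-2-[5-(methoxymethoxy)-2,2-dimethyl-2H-chromen-8-yl]propanenitrile | N#CC(Cc1c(Cl)cc(OC)c(CC=C(C)C)c1OC)c1ccc(OCOC)c2C=CC(C)(C)Oc12
F3 | step 10 | racemic 3-[6-chloro-2,4-dimethoxy-3-(3-methylbut-2-en-1-yl)phenyl]-2-[5-(methoxymethoxy)-2,2-dimethyl-2H-chromen-8-yl]propanal | O=CC(Cc1c(Cl)cc(OC)c(CC=C(C)C)c1OC)c1ccc(OCOC)c2C=CC(C)(C)Oc12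
F4 | step 10 | racemic 3-[6-chloro-2,4-dimethoxy-3-(3-methylbut-2-en-1-yl)phenyl]-2-[5-(methoxymethoxy)-2,2-dimethyl-2H-chromen-8-yl]propan-1-ol | OCC(Cc1c(Cl)cc(OC)c(CC=C(C)C)c1OC)c1ccc(OCOC)c2C=CC(C)(C)Oc12
F5 | step 10 | (2S)-3-[6-chloro-2,4-dimethoxy-3-(3-methylbut-2-en-1-yl)phenyl]-2-[5-(methoxymethoxy)-2,2-dimethyl-2H-chromen-8-yl]propan-1-ol | OC[C@@H](Cc1c(Cl)cc(OC)c(CC=C(C)C)c1OC)c1ccc(OCOC)c2C=CC(C)(C)Oc12
F6 | step 12 | lithium alkoxide of the C8–C8a aryne derived from 23 | [Li+].[O-]C[C@H](CC1=C(OC)C(CC=C(C)C)=C(OC)C#C1)c1ccc(OCOC)c2C=CC(C)(C)Oc12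
F7 | step 12 | 8-lithio derivative of 24 | COc1c([Li])c2c(c(OC)c1CC=C(C)C)C[C@H](c1ccc(OCOC)c3c1OC(C)(C)C=C3)CO2
F8 | step 7 | 1,3-dimethoxybenzene | COc1cccc(OC)c1
F9 | step 7 | (2,6-dimethoxyphenyl)lithium | [Li]c1c(OC)cccc1OC
F10 | step 7 | 1,3-dimethoxy-2-(3-methylbut-2-en-1-yl)benzene | COc1cccc(OC)c1CC=C(C)C
F11 | step 7 | 2-[3,5-dimethoxy-4-(3-methylbut-2-en-1-yl)phenyl]-4,4,5,5-tetramethyl-1,3,2-dioxaborolane | COc1cc(B2OC(C)(C)C(C)(C)O2)cc(OC)c1CC=C(C)C
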